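**Compound numbers used throughout**

1 6-bromoisatin · 2 5,6-dibromoisatin · 3 di-tert-butyl dicarbonate · 4 N-Boc-5,6-dibromoisatin · 5 dimethylamine · 6 ortho-(Boc-amino)aryl α-ketoamide · 7 carbon tetrabromide · 8 (dibromomethylene)triphenylphosphorane (not isolated) · 9 dibromoalkene, precursor of the key step · 10 N-Boc-2,5,6-tribromoindole-3-carboxamide, product of the key step · 11 N–H indole amide · 12 N-methyl indole amide · 13 amine–borane adduct (not isolated) · 14 tertiary amine · 15 target

Assumption: 1, 3, 5 (as a THF solution) and 7 are taken as commercial. Indole numbering is used for all ring positions.

## Analysis of the target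

Target 15 is an indole, a benzene ring fused to a pyrrole ring, that carries a methyl group on N1, bromine at C2, C5 and C6, and a CH2–N(CH3)2 oxide side chain on C3. It has no stereocentre and no stereogenic double bond, so the whole problem is one of regiochemistry and chemoselectivity. The amine oxide is the most delicate group: hydrides, phosphines and low-valent metals reduce it, and heat or acid can make it rearrange or fragment. The C3–CH2–N bond is of the gramine type and ionises to a 3-methyleneindoleninium ion once nitrogen becomes a leaving group, and the three C–Br bonds exclude organolithium reagents, dissolving metals and catalytic hydrogenation. The main difficulty is to place three bromines at defined positions, because bromination of a finished indole does not cleanly distinguish C5 and C6 from C4 and C7. The strategy rests on C2, which is bonded to N1, to C3 and to bromine, and can therefore be the CBr2 carbon of a 1,1-dibromoalkene whose other carbon is C3, giving one bromide to nitrogen and keeping the other. The side-chain carbon at the amide oxidation level is the C2 carbonyl of an isatin, so isatin 2 supplies the benzene ring with both bromines, N1, C3 and the side-chain carbon in one piece.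

## Retrosynthetic reasoning

**N–O bond.** The last bond made is the N–O bond of 15, which leads back to the tertiary amine 14. The amine oxide would not survive a hydride, a phosphine or an alkylating agent, so it cannot pass through any earlier step. The forward reaction only has to deliver one oxygen atom to the most nucleophilic atom of 14 without touching the brominated ring.

**Side-chain methylene.** Amine 14 is taken back to the tertiary amide 12 by restoring a carbonyl oxygen on the exocyclic carbon. Cutting the CH2–N bond instead would need an electrophilic C3-methylene unit, which is unstable for the same reason gramines are, or an aminomethylation of a deactivated indole already brominated at C2. The amide is robust through all earlier steps. The forward reaction must reduce C=O to CH2 without touching three C–Br bonds, which points to an electrophilic hydride.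

**N1–CH3 and N1–CO2tBu.** The N-methyl group of 12 is removed to give the N–H indole 11, and 11 is the deprotected form of carbamate 10. The methyl group cannot be present earlier. The ring closure needs a nitrogen that still carries a hydrogen, and the isatin only opens to an amine when its nitrogen carries an acyl group. The Boc group meets both needs and is then exchanged for methyl.

**N1–C2 (key disconnection).** Carbamate 10 is opened between N1 and C2 to the dibromoalkene 9. This cut is chosen because it explains the C2 bromine as the bromine that stays when the other leaves. It also removes any halogenation of an indole from the plan and leaves an acyclic precursor in which every substituent already sits on the right atom. The forward reaction must make the carbamate nitrogen attack the CBr2 carbon, not the amide carbonyl, and must leave the two aryl bromides alone.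

**C2=C3.** Alkene 9 is cut at its double bond into ketone 6 and a one-carbon CBr2 unit that comes from 7 through ylide 8. The ketone is an aryl glyoxylamide, whose ketone carbonyl is activated by the neighbouring amide. The forward olefination has to pick this carbonyl over the amide and carbamate carbonyls, which are far less electrophilic.

**Amide C–N and the isatin.** Ketoamide 6 is cut at the amide C–N bond to the N-Boc isatin 4 and amine 5. Opening of the five-membered ring at C2 reveals the ketone, the amide and the carbamate N–H at once. Compound 4 comes from isatin 2 and 3, and 2 from 1 by bromination at C5, the position para to nitrogen. Both ring bromines are thus in place before any other bond is made.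

## Alternatives that were turned down

Alternative 1: The benzene ring is cut at C4–C5 and C6–C7. In the forward sense the pyrone diene of methyl 1-methyl-5-oxo-1,5-dihydropyrano[3,4-b]pyrrole-3-carboxylate (A2) would add bis(trimethylsilyl)acetylene (A3) across C4 and C7. Decarboxylative cycloreversion would then aromatise the adduct to methyl 1-methyl-5,6-bis(trimethylsilyl)indole-3-carboxylate (A1). The two silyl groups would later be exchanged for bromine by ipso substitution.
- For it: the symmetrical alkyne fixes the 5,6-pattern without ambiguity, and the N-methyl group is present from the start. On that last point it is stronger than the chosen route, which spends two steps on exchanging Boc for methyl.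
- Against it: A2 is itself a trisubstituted pyrrole lactone that needs several steps. A3 is a bulky, unactivated dienophile that needs forcing temperatures. A1 still lacks all three bromines. Two ipso-bromodesilylations and a C2 bromination must then be run on an electron-rich ring on which protodesilylation and bromination elsewhere compete. The ester must also be converted into the amine afterwards.
- Comparison: the route is longer and puts its halogen problem at the end. The chosen route places all three bromines by construction and offers that in exchange for the protecting-group steps.

Alternative 2: The benzene ring is cut at C7–C7a and C3a–C4. Under acid, N,N,1-trimethylpyrrole-3-carboxamide (A5) would attack both masked aldehyde carbons of 3,4-dibromo-2,5-dimethoxytetrahydrofuran (A6) through its free α and β positions. Loss of the oxygen leaving groups would then aromatise the new ring and give 5,6-dibromo-N,N,1-trimethylindole-3-carboxamide (A4).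
- For it: it is short and convergent. Pyrrole A5 brings the N-methyl group and the amide, acetal A6 brings the 5,6-dibromo pattern, and A4 is one bromination away from compound 12. On step count it is clearly stronger than the chosen route.
- Against it: A5 is a pyrrole deactivated by its carboxamide, and it must attack twice at acetal carbons that a neighbouring bromine makes less electrophilic. The acetal A6 would be used as its mixture of diastereomers, which does not matter for the outcome but does not help the second closure either. After the first attack the pyrrolylcarbinyl cation can be trapped by a second molecule of A5 in place of the ring's own β position, the usual route to oligomers. Attack through the other α position of A5 leads nowhere. Aromatisation must then eliminate the bridging oxygen while both bromines stay, although elimination of a bromide from C5 or C6 is at least as easy. The C2 bromine would finally be put in by a late halogenation of a deactivated indole.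
- Comparison: the chosen route is longer, but each of its bond-forming steps belongs to a well-established class, and no step depends on a double substitution between two deactivated partners.

Alternative 3: The pyrrole ring is cut at C2–C3. Mild base would form the ester enolate of methyl 2-[4,5-dibromo-2-(dibromomethylideneamino)phenyl]acetate (A8). The enolate would attack the N=CBr2 carbon, expel bromide and give methyl 2,5,6-tribromo-1H-indole-3-carboxylate (A7).
- For it: it also brings in the C2 bromine by construction. The N=CBr2 carbon of A8 is an imidoyl-halide-type electrophile, more reactive than the CBr2 carbon of an acrylamide, and a carbon nucleophile cannot be diverted into an acyl transfer. On the ease of the bond-forming event it is therefore stronger than the chosen route. The indole N–H of A7 is free for methylation without a protecting group.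
- Against it: the closure offers no geometric advantage, because the C=N bond lies inside the new ring and the mode is 5-endo-trig, as in the chosen route. The free ortho-amino ester from which A8 would be made closes onto its own ester to a lactam, so nitrogen must be carried from a nitro group through a formamide and an isocyanide before the two bromine atoms are put on the isocyanide carbon. The N=CBr2 group is sensitive to moisture. The ester of A7 is a vinylogous carbamate that resists aminolysis, and its reduction would pass through a 3-hydroxymethylindole that ionises easily.
- Comparison: the more electrophilic carbon and the free N–H are paid for with a longer and more fragile preparation of the precursor and with extra steps on the side chain. The chosen route starts from a stable isatin and receives the amide oxidation level directly from the ring opening.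

Key step: step 5

## Route

Step 1
Reactants: 1 6-bromoisatin
Product: 2 5,6-dibromoisatin
Conditions: Br2 (1.05 equiv), AcOH, 70 °C
Reagents that add atoms: bromine, BrBr
Why: Electrophilic aromatic bromination; C5 is para to the anilide nitrogen, the strongest director, and is where isatins brominate first, whereas C7 lies between nitrogen and the existing bromine and should react only with excess reagent.

Step 2
Reactants: 2 5,6-dibromoisatin; 3 di-tert-butyl dicarbonate
Product: 4 tert-butyl 5,6-dibromo-2,3-dioxoindoline-1-carboxylate
Conditions: Boc2O (1.2 equiv), DMAP (5 mol %), THF, 0 °C to rt
Reagents that add atoms: none
Why: DMAP-catalysed N-acylation of the lactam N–H; the Boc group turns C2 into an imide carbonyl for step 3 and later leaves the nitrogen as an acidic carbamate N–H for step 5.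

Step 3
Reactants: 4 tert-butyl 5,6-dibromo-2,3-dioxoindoline-1-carboxylate; 5 dimethylamine
Product: 6 tert-butyl N-{4,5-dibromo-2-[2-(dimethylamino)-2-oxoacetyl]phenyl}carbamate
Conditions: Me2NH (2 M in THF, 1.1 equiv), THF, −20 to 0 °C
Reagents that add atoms: none
Why: Ring-opening aminolysis of an N-acylisatin; attack at the imide carbonyl C2 expels the carbamate nitrogen irreversibly, while addition to the C3 ketone is reversible, so the open α-ketoamide should result.

Step 4
Reactants: 6 tert-butyl N-{4,5-dibromo-2-[2-(dimethylamino)-2-oxoacetyl]phenyl}carbamate; 7 carbon tetrabromide
Product: 9 tert-butyl N-{4,5-dibromo-2-[1,1-dibromo-3-(dimethylamino)-3-oxoprop-1-en-2-yl]phenyl}carbamate, via dibromomethylenetriphenylphosphorane 8 (not isolated)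
Conditions: CBr4 (2 equiv), PPh3 (4 equiv), CH2Cl2, 0 °C to reflux
Reagents that add atoms: none
Why: Ramirez dibromo-olefination, a Wittig reaction of ylide 8; the aryl ketone is activated by the adjacent amide carbonyl as in α-keto esters, the amide and carbamate carbonyls are inert to the ylide, and no alkene geometry arises because both new substituents are bromine.

Step 5
Reactants: 9 tert-butyl N-{4,5-dibromo-2-[1,1-dibromo-3-(dimethylamino)-3-oxoprop-1-en-2-yl]phenyl}carbamate
Product: 10 tert-butyl 2,5,6-tribromo-3-(dimethylcarbamoyl)indole-1-carboxylate
Conditions: Cs2CO3 (1.5 equiv), CuI (10 mol %), 1,10-phenanthroline (20 mol %), MeCN, 60 °C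
Reagents that add atoms: none
Why: Cs2CO3 removes the carbamate N–H, which the dibrominated ring acidifies, and the nitrogen anion adds to the CBr2 carbon, the β-carbon of the acrylamide, so that the charge arrives on the α-carbon where the amide carbonyl and the aryl ring stabilise it; loss of bromide then restores the C2=C3 double bond as part of the aromatic pyrrole (addition–elimination, vinylic substitution). In parallel the monovalent copper amidate formed from CuI and 1,10-phenanthroline can insert into the vinyl C–Br bond next to nitrogen and form the same N1–C2 bond by reductive elimination, so both pathways converge on 10. The closest known reaction type is the synthesis of 2-haloindoles from ortho-(2,2-dihalovinyl)anilines and their N-acyl derivatives by intramolecular vinylic amination, base-promoted or catalysed by copper or palladium. The one ring closed is the pyrrole ring (N1, C2, C3, C3a, C7a), formally in the 5-endo-trig mode; the tetrasubstituted alkene twists the aryl ring out of the alkene plane, which puts nitrogen above the π* lobe of the CBr2 carbon and makes this mode accessible. No stereocentre is formed, and since either bromine on the alkene carbon leads to the same product, it does not matter which one leaves. The step needs nitrogen to attack the CBr2 carbon and not the amide carbonyl, which the poor acyl-donor ability of the tertiary amide secures, because a dimethylamide ion would have to leave. It also needs a vinyl bromide and not an aryl bromide to react: only the vinyl bromides are conjugated to the amide and within reach of nitrogen, while the aryl bromides are not activated for substitution and should be slow towards copper at 60 °C. Substitution stops after one bromine because the product has no N–H left to act as a nucleophile, and partial loss of the Boc group under the basic conditions would be harmless because step 6 removes it.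

Step 6
Reactants: 10 tert-butyl 2,5,6-tribromo-3-(dimethylcarbamoyl)indole-1-carboxylate
Product: 11 2,5,6-tribromo-N,N-dimethyl-1H-indole-3-carboxamide
Conditions: TFA, CH2Cl2, 0 °C to rt
Reagents that add atoms: none
Why: Acidolysis of a tert-butyl carbamate with loss of the tert-butyl cation and decarboxylation; the 3-carboxamide disfavours protonation at C3, so the 2-bromoindole should not be hydrolysed in anhydrous acid.

Step 7
Reactants: 11 2,5,6-tribromo-N,N-dimethyl-1H-indole-3-carboxamide
Product: 12 2,5,6-tribromo-N,N,1-trimethylindole-3-carboxamide
Conditions: MeI (1.5 equiv), K2CO3 (2 equiv), DMF, rt
Reagents that add atoms: iodomethane, CI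
Why: SN2 N-alkylation of the indolide anion; the carboxamide and three bromines acidify the N–H enough for carbonate, and the ring nitrogen is the only nucleophilic site.

Step 8
Reactants: 12 2,5,6-tribromo-N,N,1-trimethylindole-3-carboxamide
Product: 14 1-(2,5,6-tribromo-1-methylindol-3-yl)-N,N-dimethylmethanamine, via amine–borane adduct 13 (not isolated)
Conditions: BH3·THF (4 equiv), THF, 0 °C to 65 °C; MeOH quench; 2 M HCl, 60 °C; NaOH work-up
Reagents that add atoms: none
Why: Borane reduction of a tertiary amide; the electrophilic hydride binds the electron-rich carbonyl oxygen, the hemiaminal collapses to an iminium ion and a second hydride gives the amine, held as adduct 13 until acid hydrolysis. Borane leaves aryl and heteroaryl C–Br bonds alone, unlike LiAlH4, and excess hydride is destroyed with methanol before acid is added so that the indole double bond is not reduced.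

Step 9
Reactants: 14 1-(2,5,6-tribromo-1-methylindol-3-yl)-N,N-dimethylmethanamine
Product: 15 1-(2,5,6-tribromo-1-methylindol-3-yl)-N,N-dimethylmethanamine N-oxide
Conditions: mCPBA (1.05 equiv), CH2Cl2, −20 to 0 °C; aq. K2CO3 wash, basic alumina, no heating
Reagents that add atoms: 3-chloroperoxybenzoic acid, O=C(OO)c1cccc(Cl)c1
Why: Peracid N-oxidation of a tertiary amine; the sp3 nitrogen is far more nucleophilic than the tribrominated indole π system, so oxygen transfer at low temperature should be selective, and the basic work-up removes the acid that could promote ionisation of the C3–CH2–N bond.

## Compound list

1 | 6-bromoisatin (6-bromo-1H-indole-2,3-dione) | O=C1Nc2cc(Br)ccc2C1=O | starting material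
2 | 5,6-dibromoisatin (5,6-dibromo-1H-indole-2,3-dione) | O=C1Nc2cc(Br)c(Br)cc2C1=O | intermediate
3 | di-tert-butyl dicarbonate | CC(C)(C)OC(=O)OC(=O)OC(C)(C)C | starting material
4 | tert-butyl 5,6-dibromo-2,3-dioxoindoline-1-carboxylate | CC(C)(C)OC(=O)N1C(=O)C(=O)c2cc(Br)c(Br)cc21 | intermediate
5 | dimethylamine | CNC | starting material
6 | tert-butyl N-{4,5-dibromo-2-[2-(dimethylamino)-2-oxoacetyl]phenyl}carbamate | CN(C)C(=O)C(=O)c1cc(Br)c(Br)cc1NC(=O)OC(C)(C)C | intermediate
7 | carbon tetrabromide | BrC(Br)(Br)Br | starting material
8 | (dibromomethylene)triphenylphosphorane | BrC(Br)=P(c1ccccc1)(c1ccccc1)c1ccccc1 | intermediate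
9 | tert-butyl N-{4,5-dibromo-2-[1,1-dibromo-3-(dimethylamino)-3-oxoprop-1-en-2-yl]phenyl}carbamate | CN(C)C(=O)C(=C(Br)Br)c1cc(Br)c(Br)cc1NC(=O)OC(C)(C)C | intermediate
10 | tert-butyl 2,5,6-tribromo-3-(dimethylcarbamoyl)indole-1-carboxylate | CN(C)C(=O)c1c(Br)n(C(=O)OC(C)(C)C)c2cc(Br)c(Br)cc12 | intermediate
11 | 2,5,6-tribromo-N,N-dimethyl-1H-indole-3-carboxamide | CN(C)C(=O)c1c(Br)[nH]c2cc(Br)c(Br)cc12 | intermediate
12 | 2,5,6-tribromo-N,N,1-trimethylindole-3-carboxamide | CN(C)C(=O)c1c(Br)n(C)c2cc(Br)c(Br)cc12 | intermediate
13 | borane adduct of 1-(2,5,6-tribromo-1-methylindol-3-yl)-N,N-dimethylmethanamine | Cn1c(Br)c(C[N+](C)(C)[BH3-])c2cc(Br)c(Br)cc21 | intermediate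
14 | 1-(2,5,6-tribromo-1-methylindol-3-yl)-N,N-dimethylmethanamine | Cn1c(Br)c(CN(C)C)c2cc(Br)c(Br)cc21 | intermediate
15 | 1-(2,5,6-tribromo-1-methylindol-3-yl)-N,N-dimethylmethanamine N-oxide | Cn1c(Br)c(C[N+](C)(C)[O-])c2cc(Br)c(Br)cc21 | target

## Step count and least certain steps

Total: 9 steps. Longest linear sequence: 9 steps, from 1 to 15.

**Step 5 (key step).** The ring closure may be slower than side processes. The carbamate may be cleaved under the basic conditions before it has closed, or nitrogen may attack the amide carbonyl and form the lactam instead of the pyrrole ring. Fallback: the Boc group of 9 is removed first with TFA in CH2Cl2 to give the free aniline 2-(2-amino-4,5-dibromophenyl)-3,3-dibromo-N,N-dimethylprop-2-enamide F1. F1 is then closed by a palladium-catalysed intramolecular amination (Pd(P(t-Bu)3)2, K3PO4, toluene, 100 °C). Zerovalent palladium inserts into the more reactive gem-dibromovinyl C–Br bond, and reversible oxidative addition with this bulky phosphine should spare the aryl bromides and the product C2–Br bond. This gives the N–H indole directly, so the fallback returns to the route at 11.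

**Step 4.** Olefination at a hindered ketone that is hydrogen-bonded to the carbamate N–H may be slow. The ylide may then be consumed unproductively, or the phosphorus dibromide by-product may attack the carbamate. Fallback: ketone 6 is condensed with hydrazine hydrate in EtOH to the hydrazone tert-butyl N-{4,5-dibromo-2-[2-(dimethylamino)-1-hydrazinylidene-2-oxoethyl]phenyl}carbamate F2. F2 is treated with 7, catalytic CuCl and aqueous ammonia in DMSO at rt. This copper-catalysed olefination of an N-unsubstituted hydrazone with a polyhalomethane proceeds with loss of nitrogen and returns to the route at 9.

**Step 8.** The reduction may go too far or stop short. The C–N bond may be cleaved by hydrogenolysis through a 3-methyleneindoleninium ion, the indole C2=C3 bond may be reduced during the acidic break-up, or the amine–borane adduct may be cleaved incompletely. Fallback: amide 12 is reduced only to the aldehyde oxidation level with Cp2Zr(H)Cl in THF at rt, giving 2,5,6-tribromo-1-methylindole-3-carbaldehyde F3. Reductive amination of F3 with 5 and NaBH(OAc)3 in 1,2-dichloroethane returns to the route at 14.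

**Step 9.** The amine oxide may be lost on isolation, by acid-promoted ionisation of the C3–CH2–N bond or by Meisenheimer-type rearrangement on warming, or the peracid may attack the indole π bond. Fallback: the N–O bond is brought in ready-made. Amine 14 is quaternised with MeI in MeCN to [(2,5,6-tribromo-1-methylindol-3-yl)methyl]trimethylammonium iodide F4. F4 is heated gently with free N,N-dimethylhydroxylamine in MeCN without added base, so that nitrogen and not oxygen is alkylated and trimethylamine is displaced. Work-up with aqueous K2CO3 then gives 15.

## Further compounds

F1 | step 5 | 2-(2-amino-4,5-dibromophenyl)-3,3-dibromo-N,N-dimethylprop-2-enamide | CN(C)C(=O)C(=C(Br)Br)c1cc(Br)c(Br)cc1N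
F2 | step 4 | tert-butyl N-{4,5-dibromo-2-[2-(dimethylamino)-1-hydrazinylidene-2-oxoethyl]phenyl}carbamate (either C=N isomer) | CN(C)C(=O)C(=NN)c1cc(Br)c(Br)cc1NC(=O)OC(C)(C)C
F3 | step 8 | 2,5,6-tribromo-1-methylindole-3-carbaldehyde | Cn1c(Br)c(C=O)c2cc(Br)c(Br)cc21
F4 | step 9 | [(2,5,6-tribromo-1-methylindol-3-yl)methyl]trimethylammonium iodide | Cn1c(Br)c(C[N+](C)(C)C)c2cc(Br)c(Br)cc21.[I-]
A1 | alternative 1 | methyl 1-methyl-5,6-bis(trimethylsilyl)indole-3-carboxylate | COC(=O)c1cn(C)c2cc([Si](C)(C)C)c([Si](C)(C)C)cc12
A2 | alternative 1 | methyl 1-methyl-5-oxo-1,5-dihydropyrano[3,4-b]pyrrole-3-carboxylate | CN1C=C(C(=O)OC)C2=CC(=O)OC=C12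
A3 | alternative 1 | bis(trimethylsilyl)acetylene | C[Si](C)(C)C#C[Si](C)(C)C
A4 | alternative 2 | 5,6-dibromo-N,N,1-trimethylindole-3-carboxamide | CN(C)C(=O)c1cn(C)c2cc(Br)c(Br)cc12
A5 | alternative 2 | N,N,1-trimethylpyrrole-3-carboxamide | CN(C)C(=O)c1ccn(C)c1
A6 | alternative 2 | 3,4-dibromo-2,5-dimethoxytetrahydrofuran (mixture of diastereomers) | COC1OC(OC)C(Br)C1Br
A7 | alternative 3 | methyl 2,5,6-tribromo-1H-indole-3-carboxylate | COC(=O)c1c(Br)[nH]c2cc(Br)c(Br)cc12
A8 | alternative 3 | methyl 2-[4,5-dibromo-2-(dibromomethylideneamino)phenyl]acetate | COC(=O)Cc1cc(Br)c(Br)cc1N=C(Br)Br
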